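I read each flask at 5.0 h, so I asked what fraction of each charge was left by then, and what that fraction implied for the target.

| flask | substrate | precatalyst | temperature | remark | time |
|---|---|---|---|---|---|
| alpha | 0.39 M | 15 mM | −20 °C | run made earlier |  |
| epsilon | 0.62 M | 15 mM | 13 °C | run made earlier |  |
| theta | 0.28 M | 30 mM | −20 °C | run made earlier |  |
| Saturday's | 0.28 M | 15 mM | 5 °C |  | 5.0 h |
| Tuesday's | 0.28 M | 15 mM | 25 °C |  | 5.0 h |
| Sunday's | 0.28 M | 15 mM | −15 °C |  | 5.0 h |
| Friday's | 0.28 M | 15 mM | −35 °C |  | 5.0 h |

| run | time / h | target / % | over-reaction product / % | substrate / % |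
|---|---|---|---|---|
| alpha | 2.50 | 0.4 | 0 | 100.3 |
| alpha | 5.00 | 0 | 0 | 100.4 |
| alpha | 6.00 | 0.1 | 0 | 99.8 |
| alpha | 8.00 | 0.5 | 0 | 99.3 |
| alpha | 10.0 | 0 | 0 | 98.5 |
| epsilon | 0.250 | 0.7 | 0.5 | 95.8 |
| epsilon | 0.417 | 3.3 | 1.2 | 91.8 |
| epsilon | 0.833 | 9.7 | 13.8 | 75.1 |
| epsilon | 1.50 | 17.4 | 45.9 | 36.5 |
| epsilon | 3.00 | 3.1 | 95.7 | 0.3 |
| theta | 0.833 | 1.4 | 0 | 100.7 |
| theta | 1.33 | 0.4 | 0 | 99.7 |
| theta | 3.00 | 0.7 | 0.5 | 99.3 |
| theta | 5.00 | 0.8 | 0 | 99.7 |
| theta | 10.0 | 1.5 | 0.3 | 98.0 |

(readings scatter by 1 percentage point)

* the flask that comes out highest in share of target in all that became target or over-reaction product, or "all alike" when all lie within 1.5 percentage points (Saturday's / Tuesday's / Sunday's / Friday's / all alike)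
* share of target in all that became target or over-reaction product, Saturday's
* share of target in all that became target or over-reaction product, Tuesday's
* share of target in all that became target or over-reaction product, Sunday's
* share of target in all that became target or over-reaction product, Friday's



The epsilon run gave me a ladder at 13 °C. The first rung was the target. Between the readings at 0.833 h and 1.50 h, the gain in over-reaction product, set against the mean target, read as a target half-life of 0.195 h. Next came the substrate. Its fraction left gave a half-life of 0.641 h over the same stretch, longer than the target's. The opening was slower again: the first reading gave a substrate half-life of 4.04 h, longer than the later one, so the epsilon flask started with a delay. The last rung was the alpha run at −20 °C, whose last reading gave a substrate half-life of 459 h, far beyond the reading time, though that reading rests on a loss of 1.50 % against a scatter of 1 percentage point.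

The substrate and target half-lives read over that stretch of the epsilon run stood in the ratio 3.28. I carried it as the wear ratio, the substrate's half-life divided by the target's, a selectivity factor. My rule worked from the fraction left, for two first-order steps in a row with the wear ratio held at epsilon's reading: target equals the fraction left minus that fraction raised to the wear ratio, divided by the wear ratio less one. The share is that target over the fraction converted. At epsilon's pace I reckoned 5.0 h to leave 0.448 % of the substrate, and Tuesday's was warmer still. The rule then gave a share of 0.197 %. As the fraction left neared one, the share climbed toward the whole. At alpha's pace I reckoned 5.0 h to leave 99.2 % of the substrate, and the rule gave a share of 98.8 %.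

The forecast chose Friday's, with 20 % for Saturday's, 1 % for Tuesday's, 80 % for Sunday's and 85 % for Friday's. It said: “The target is an intermediate that is over-reacted quickly”. I agreed on the order, but I put Sunday's and Friday's above its figures.

The flasks gave Friday's as highest: 14.1 % for Saturday's, 0 % for Tuesday's, 85.1 % for Sunday's and 99.2 % for Friday's.

    substrate + free catalyst → catalyst intermediate (k = 0.0460 M⁻¹ s⁻¹, Ea = 61.0 kJ mol⁻¹)
    catalyst intermediate → free catalyst + target (k = 0.0250 s⁻¹, Ea = 80.0 kJ mol⁻¹)
    target → over-reaction product (k = 3.50 × 10⁻⁴ s⁻¹, Ea = 75.0 kJ mol⁻¹)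
    precatalyst ⇌ free catalyst (K = 1.70, k = 2.90 × 10⁻⁵ s⁻¹, Ea = 95.0 kJ mol⁻¹, ΔH = 21.0 kJ mol⁻¹)
    (constants at 5 °C)

Saturday's kept 12 % of its substrate, and the wear ratio gave a share of 6.03 % there, less than the flask's 14.1 %. I then took Tuesday's flask run at 0 °C, which kept 56 % of its substrate. The same reckoning gave a share of 41.0 %, and the share in that flask came out at 37.5 %.

All runs were computed for an exercise; the scatter is artificial.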